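The readings were generated by integration with made-up constants; scatter was added.

If two isothermal runs at different charges give the same early fractions, the chair opened, the early steps of those runs may be reckoned first order and a peak time tried on a new charge at that temperature.

| flask | starting material | remark | time |
|---|---|---|---|
| north-west | 0.097 M | run made earlier |  |
| east | 0.15 M | run made earlier |  |
| flask | 0.069 M |  | 4.0 d |

- north-west (time / d: intermediate A / %, target / %): 0.0208: 43, 0; 0.0556: 54, 4; 0.104: 49, 8; 0.250: 29, 11; 0.500: 19, 16; 1.04: 13, 25; 2.50: 6, 35
- east (time / d: intermediate A / %, target / %): 0.0208: 44, 0; 0.0556: 54, 1; 0.104: 49, 5; 0.250: 32, 9; 0.500: 19, 17; 1.04: 10, 23; 2.50: 8, 37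

(standard deviation of a reading: 1.5 percentage points)

- a reading or a percentage of target counts all its forms, free or not

* time up to 4.0 d at which intermediate A stands highest
* the amount of intermediate A, in percent of the starting material charged, at that time

The first speaker noted that the east charge is 1.55 times the north-west charge. Yet the runs read 54% and 54% intermediate A at 0.0556 d. The flask's charge lies below both, so she asked for a time that holds the charge out of the reckoning.

The second speaker split the curve into a slow fall and a fast rise. From the mean readings at 0.104 d and 0.250 d he read a fall constant of 3.25 d⁻¹. Run back to the start, that line begins at 68.7% of the charge. The shortfall below it at 0.0208 d gave a rise constant of 57.7 d⁻¹, far faster than the fall. Both constants come from fractions of the charge, so he carried them to the flask unchanged.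

He then took the logarithm of their ratio over their difference. That gave 0.0529 d, the crossover time: the moment when filling and fading of intermediate A balance, for two first-order stages in series. His curve stands at 54.6% of the charge there, and he committed the flask to these two numbers.

The forecast gave 0.065 d (0.045 d to 0.085 d), later than the crossover time, and 55% (52% to 58%), holding that the flask “should follow the same curve”.

The flask peaks at 0.0535 d with 53.8% of the charge as intermediate A.

    starting material ⇌ intermediate A (K = 2.00, k = 4.20 × 10⁻⁴ s⁻¹)
    starting material ⇌ intermediate B (K = 7.00, k = 2.50 × 10⁻⁵ s⁻¹)
    intermediate A → target (k = 1.10 × 10⁻⁵ s⁻¹)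
    intermediate B ⇌ intermediate A (k = 7.70 × 10⁻⁶ s⁻¹)
    starting material + target ⇌ idle adduct, settled at all times (K = 250 M⁻¹)

The crossover time, read from the two runs with their scatter, lies beside that peak time. At 0.0535 d the idle adduct in the flask, which takes two partners and counts as two, stands at 3.52% of the charge. Carried to this flask at twice the dilution, the crossover time stays 0.0529 d, and the diluted flask peaks at 0.0538 d.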